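The butenolide (O1, C2=O, C3, C4, C5; exocyclic C5=C6) is disconnected at C4–C5. Both carbons are acceptor sites of a masked 4-oxo-2-enoic acid, whose oxygens at C2 and C5 stand in a dissonant 1,4-relationship; C4 is therefore brought in with inverted polarity as an alkenyl iodide. The precursor is an open-chain (E)-enol ester in which O1–C5 already exists and C6 carries the complete (S)-configured furanoterpenoid chain. One intramolecular Mizoroki–Heck reaction forms C4–C5, closes the lactone 5-exo and, by β-hydride loss from C5, sets the (Z)-exocyclic alkene. The chain derives from farnesyl bromide; its stereocentre from Ru–BINAP hydrogenation.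

Key step: step 12

Remark: locants used throughout are lactone ring O1, C2 (C=O), C3 (bears CH2OH), C4 (ring CH) and C5; C6 is the exocyclic alkene carbon and C7 the methyl-bearing stereocentre, which the SMILES defines as (S).

Step 1
Reactants: 1 furan-3-ylmethanol
Product: 2 3-(chloromethyl)furan
Conditions: SOCl2, pyridine, Et2O, 0 °C
Reagents that add atoms: thionyl chloride, O=S(Cl)Cl
Why: Chlorodehydroxylation of a primary alcohol with SOCl2, with pyridine buffering the HCl that would otherwise polymerise the furan.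

Step 2
Reactants: 2 3-(chloromethyl)furan; 3 (2E,6E)-farnesyl bromide
Product: 5 3-[(3E,7E)-4,8,12-trimethyltrideca-3,7,11-trien-1-yl]furan, via (furan-3-ylmethyl)magnesium chloride 4 (not isolated)
Conditions: Mg, THF, 0 °C to rt; then 3, Li2CuCl4 (3 mol%), THF, 0 °C
Reagents that add atoms: none
Why: Grignard formation followed by Li2CuCl4-catalysed (Kochi-type) allylic cross-coupling, which for a primary allylic bromide should occur at the α-carbon (SN2) with retention of the (E)-alkene.

Step 3
Reactants: 5 3-[(3E,7E)-4,8,12-trimethyltrideca-3,7,11-trien-1-yl]furan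
Product: 6 (2E,6E,10E)-13-(furan-3-yl)-2,6,10-trimethyltrideca-2,6,10-trien-1-ol
Conditions: SeO2 (0.2 equiv), t-BuOOH (3 equiv), salicylic acid (0.1 equiv), CH2Cl2, 0 °C to rt, stopped at partial conversion
Reagents that add atoms: tert-butyl hydroperoxide, CC(C)(C)OO
Why: Catalytic SeO2 allylic oxidation (ene reaction, then 2,3-sigmatropic shift) should attack the (E)-methyl group of the terminal, least hindered and most electron-rich trisubstituted alkene and give the (E)-allylic alcohol.

Step 4
Reactants: 6 (2E,6E,10E)-13-(furan-3-yl)-2,6,10-trimethyltrideca-2,6,10-trien-1-ol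
Product: 7 (2S,6E,10E)-13-(furan-3-yl)-2,6,10-trimethyltrideca-6,10-dien-1-ol
Conditions: Ru(OAc)2[(S)-BINAP] (1 mol%), H2 (50 atm), MeOH, 25 °C
Reagents that add atoms: none
Why: Noyori hydroxyl-directed asymmetric hydrogenation reduces only the alkene of the allylic alcohol (isolated trisubstituted alkenes and the furan are inert), and the (S)-BINAP ligand should set C2 as (S) if it selects the same enantioface, relative to the C(OH)–C=C unit, as in the geraniol to (R)-citronellol reduction.

Step 5
Reactants: 7 (2S,6E,10E)-13-(furan-3-yl)-2,6,10-trimethyltrideca-6,10-dien-1-ol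
Product: 8 (2S,6E,10E)-13-(furan-3-yl)-2,6,10-trimethyltrideca-6,10-dienal
Conditions: Dess–Martin periodinane, NaHCO3, CH2Cl2, 0 °C to rt; used crude
Reagents that add atoms: none
Why: Buffered Dess–Martin oxidation is neutral enough to spare the furan and alkenes and to leave the α-stereocentre of the aldehyde unepimerised.

Step 6
Reactants: 8 (2S,6E,10E)-13-(furan-3-yl)-2,6,10-trimethyltrideca-6,10-dienal
Product: 9 3-[(3E,7E,12S)-4,8,12-trimethyltetradeca-3,7-dien-13-yn-1-yl]furan
Conditions: dimethyl (1-diazo-2-oxopropyl)phosphonate, K2CO3, MeOH, 0 °C to rt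
Reagents that add atoms: dimethyl (1-diazo-2-oxopropyl)phosphonate, CC(=O)C(=[N+]=[N-])P(=O)(OC)OC
Why: Seyferth–Gilbert homologation with the Ohira–Bestmann reagent under K2CO3/MeOH, mild enough to keep the α-stereocentre intact.

Step 7
Reactants: 9 3-[(3E,7E,12S)-4,8,12-trimethyltetradeca-3,7-dien-13-yn-1-yl]furan
Product: 11 potassium trifluoro[(1E,3S,7E,11E)-14-(furan-3-yl)-3,7,11-trimethyltetradeca-1,7,11-trien-1-yl]borate, via alkenyl pinacol boronate 10 (not isolated)
Conditions: pinacolborane, Cp2Zr(H)Cl (10 mol%), Et3N (10 mol%), neat, 60 °C; then KHF2, MeOH/H2O, rt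
Reagents that add atoms: pinacolborane, B1OC(C)(C)C(C)(C)O1; potassium hydrogen difluoride, [K+].F[H-]F
Why: Zirconium-catalysed syn hydroboration of the terminal alkyne gives the (E)-alkenylboronate without touching the trisubstituted alkenes, and KHF2 converts it into the trifluoroborate.

Step 8
Reactants: 12 ethyl propiolate
Product: 14 ethyl (2Z)-2-(hydroxymethyl)-3-iodoprop-2-enoate, via magnesium β-iodoallenolate 13 (not isolated)
Conditions: MgI2 (1.2 equiv), CH2Cl2, 0 °C; then CH2O gas (from cracked paraformaldehyde), −20 to 0 °C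
Reagents that add atoms: magnesium iodide, [Mg+2].[I-].[I-]; formaldehyde, C=O
Why: Halo-aldol (β-iodo Morita–Baylis–Hillman) reaction in which iodide adds to the propiolate and the allenolate attacks formaldehyde on the side away from iodine, which under kinetic control should leave iodine cis to the ester (Z).

Step 9
Reactants: 14 ethyl (2Z)-2-(hydroxymethyl)-3-iodoprop-2-enoate
Product: 15 ethyl (2Z)-2-{[tert-butyl(dimethyl)silyl]oxymethyl}-3-iodoprop-2-enoate
Conditions: TBSCl, imidazole, DMF, 0 °C to rt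
Reagents that add atoms: tert-butyldimethylsilyl chloride, CC(C)(C)[Si](C)(C)Cl
Why: Standard silylation of a primary alcohol, needed because a free alcohol would compete in the copper-mediated C–O coupling of step 11.

Step 10
Reactants: 15 ethyl (2Z)-2-{[tert-butyl(dimethyl)silyl]oxymethyl}-3-iodoprop-2-enoate
Product: 16 (2Z)-2-{[tert-butyl(dimethyl)silyl]oxymethyl}-3-iodoprop-2-enoic acid
Conditions: LiOH·H2O, THF/H2O, 0 °C; acidic work-up (1 M HCl to pH 4, 0 °C)
Reagents that add atoms: lithium hydroxide, [Li+].[OH-]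
Why: Ester saponification at 0 °C, which the primary silyl ether tolerates and which cannot eliminate HI because C3 carries no hydrogen.

Step 11
Reactants: 11 potassium trifluoro[(1E,3S,7E,11E)-14-(furan-3-yl)-3,7,11-trimethyltetradeca-1,7,11-trien-1-yl]borate; 16 (2Z)-2-{[tert-butyl(dimethyl)silyl]oxymethyl}-3-iodoprop-2-enoic acid (1.5 equiv)
Product: 17 (1E,3S,7E,11E)-14-(furan-3-yl)-3,7,11-trimethyltetradeca-1,7,11-trien-1-yl (2Z)-2-{[tert-butyl(dimethyl)silyl]oxymethyl}-3-iodoprop-2-enoate
Conditions: Cu(OAc)2 (20 mol%), DMAP (20 mol%), 4 Å molecular sieves, O2 (1 atm), MeCN/CH2Cl2, 40 °C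
Reagents that add atoms: none
Why: Chan–Lam–Evans oxidative C–O coupling of an alkenyltrifluoroborate with a carboxylic acid forms the O1–C5 bond with retention of the (E)-alkene, the alkenyl iodide being inert to copper at this temperature.

Step 12
Reactants: 17 (1E,3S,7E,11E)-14-(furan-3-yl)-3,7,11-trimethyltetradeca-1,7,11-trien-1-yl (2Z)-2-{[tert-butyl(dimethyl)silyl]oxymethyl}-3-iodoprop-2-enoate
Product: 18 (5Z)-3-{[tert-butyl(dimethyl)silyl]oxymethyl}-5-[(2S,6E,10E)-13-(furan-3-yl)-2,6,10-trimethyltrideca-6,10-dien-1-ylidene]furan-2(5H)-one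
Conditions: Pd(OAc)2 (10 mol%), PPh3 (25 mol%), Ag2CO3 (2 equiv), MeCN (0.005 M), 70 °C
Reagents that add atoms: none
Why: Zerovalent palladium inserts into the C4–I bond, Ag2CO3 strips iodide, and the cationic divalent alkenylpalladium adds syn across the enol ester C5=C6 with C4 bonding to the oxygen-bearing C5; rotation about C5–C6 and syn β-hydride elimination of H–C5 then create the exocyclic alkene and release zerovalent palladium. The closest known reaction type is the intramolecular Mizoroki–Heck reaction, combined with the internal (α) regiochemistry known for cationic Heck couplings of vinyl ethers and vinyl esters. The lactone ring closes in the 5-exo-trig mode. No stereocentre is created; the alkene geometry follows from syn insertion and syn elimination on the (E)-enol ester, which places C7 cis to O1 (Z), and this is also the thermodynamically preferred isomer. The step needs 5-exo over 6-endo closure (secured by the three-atom ester tether and the cationic pathway), loss of H–C5 instead of H–C7 or of the ring carboxylate (H–C5 is allylic, α to oxygen and leads to the conjugated dienoate), and ring closure over intermolecular coupling (secured by high dilution).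

Step 13
Reactants: 18 (5Z)-3-{[tert-butyl(dimethyl)silyl]oxymethyl}-5-[(2S,6E,10E)-13-(furan-3-yl)-2,6,10-trimethyltrideca-6,10-dien-1-ylidene]furan-2(5H)-one
Product: 19 (5Z)-5-[(2S,6E,10E)-13-(furan-3-yl)-2,6,10-trimethyltrideca-6,10-dien-1-ylidene]-3-(hydroxymethyl)furan-2(5H)-one
Conditions: HF·pyridine, pyridine, THF, 0 °C to rt
Reagents that add atoms: none
Why: Buffered fluoride desilylation frees the primary alcohol without exposing the ylidenebutenolide to base or the furan to strong acid.

Compound list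
1 | furan-3-ylmethanol | OCc1ccoc1 | starting material
2 | 3-(chloromethyl)furan | ClCc1ccoc1 | intermediate
3 | (2E,6E)-1-bromo-3,7,11-trimethyldodeca-2,6,10-triene (farnesyl bromide) | CC(C)=CCC/C(C)=C/CC/C(C)=C/CBr | starting material
4 | (furan-3-ylmethyl)magnesium chloride | Cl[Mg]Cc1ccoc1 | intermediate
5 | 3-[(3E,7E)-4,8,12-trimethyltrideca-3,7,11-trien-1-yl]furan | C/C(=C\CCc1ccoc1)CC/C=C(\C)CCC=C(C)C | intermediate
6 | (2E,6E,10E)-13-(furan-3-yl)-2,6,10-trimethyltrideca-2,6,10-trien-1-ol | C/C(=C\CCc1ccoc1)CC/C=C(\C)CC/C=C(\C)CO | intermediate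
7 | (2S,6E,10E)-13-(furan-3-yl)-2,6,10-trimethyltrideca-6,10-dien-1-ol | C/C(=C\CCc1ccoc1)CC/C=C(\C)CCC[C@H](C)CO | intermediate
8 | (2S,6E,10E)-13-(furan-3-yl)-2,6,10-trimethyltrideca-6,10-dienal | C/C(=C\CCc1ccoc1)CC/C=C(\C)CCC[C@H](C)C=O | intermediate
9 | 3-[(3E,7E,12S)-4,8,12-trimethyltetradeca-3,7-dien-13-yn-1-yl]furan | C/C(=C\CCc1ccoc1)CC/C=C(\C)CCC[C@H](C)C#C | intermediate
10 | 2-[(1E,3S,7E,11E)-14-(furan-3-yl)-3,7,11-trimethyltetradeca-1,7,11-trien-1-yl]-4,4,5,5-tetramethyl-1,3,2-dioxaborolane | C/C(=C\CCc1ccoc1)CC/C=C(\C)CCC[C@H](C)/C=C/B1OC(C)(C)C(C)(C)O1 | intermediate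
11 | potassium trifluoro[(1E,3S,7E,11E)-14-(furan-3-yl)-3,7,11-trimethyltetradeca-1,7,11-trien-1-yl]borate | C/C(=C\CCc1ccoc1)CC/C=C(\C)CCC[C@H](C)/C=C/[B-](F)(F)F.[K+] | intermediate
12 | ethyl propiolate | C#CC(=O)OCC | starting material
13 | iodomagnesium 1-ethoxy-3-iodopropa-1,2-dien-1-olate | CCOC(O[Mg]I)=C=CI | intermediate
14 | ethyl (2Z)-2-(hydroxymethyl)-3-iodoprop-2-enoate | CCOC(=O)/C(CO)=C\I | intermediate
15 | ethyl (2Z)-2-{[tert-butyl(dimethyl)silyl]oxymethyl}-3-iodoprop-2-enoate | CCOC(=O)/C(CO[Si](C)(C)C(C)(C)C)=C\I | intermediate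
16 | (2Z)-2-{[tert-butyl(dimethyl)silyl]oxymethyl}-3-iodoprop-2-enoic acid | OC(=O)/C(CO[Si](C)(C)C(C)(C)C)=C\I | intermediate
17 | (1E,3S,7E,11E)-14-(furan-3-yl)-3,7,11-trimethyltetradeca-1,7,11-trien-1-yl (2Z)-2-{[tert-butyl(dimethyl)silyl]oxymethyl}-3-iodoprop-2-enoate | C/C(=C\CCc1ccoc1)CC/C=C(\C)CCC[C@H](C)/C=C/OC(=O)/C(CO[Si](C)(C)C(C)(C)C)=C\I | intermediate
18 | (5Z)-3-{[tert-butyl(dimethyl)silyl]oxymethyl}-5-[(2S,6E,10E)-13-(furan-3-yl)-2,6,10-trimethyltrideca-6,10-dien-1-ylidene]furan-2(5H)-one | C/C(=C\CCc1ccoc1)CC/C=C(\C)CCC[C@H](C)/C=C1/C=C(CO[Si](C)(C)C(C)(C)C)C(=O)O1 | intermediate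
19 | (5Z)-5-[(2S,6E,10E)-13-(furan-3-yl)-2,6,10-trimethyltrideca-6,10-dien-1-ylidene]-3-(hydroxymethyl)furan-2(5H)-one | C/C(=C\CCc1ccoc1)CC/C=C(\C)CCC[C@H](C)/C=C1/C=C(CO)C(=O)O1 | target

Total step count: 13. Longest linear sequence: 10 steps (steps 1–7 and 11–13); steps 8–10 build the acid 16 in parallel.

Steps most likely to fail

Step 12 (key ring closure). After carbopalladation the alkylpalladium at C6 may expel the ring carboxylate (β-acyloxy elimination, which reopens the lactone to a dienoic acid), may lose H–C7 and so erase the stereocentre, or the insertion may run 6-endo to a 2-pyranone. The fallback sets out from 17 and returns to the route at 18, closing the same C4–C5 bond without any metal at C6. Tin-hydride-mediated 5-exo-trig alkenyl radical cyclisation (Bu3SnH, AIBN, benzene, 80 °C, syringe-pump addition) should give the saturated 3-(silyloxymethyl)-5-alkylbutenolide F1 as a mixture of C5 epimers. Enol silylation (TBSOTf, Et3N, CH2Cl2, 0 °C) converts F1 into the 2-silyloxyfuran F2. One equivalent of PhSeCl at −78 °C selenenylates F2 at C5 to give the 5-phenylselanylbutenolide F3. Oxidation (H2O2, pyridine, CH2Cl2, 0 °C) and selenoxide syn-elimination, which can only remove a hydrogen from C6, then deliver 18, any (E)-isomer being equilibrated to (Z) with a trace of I2.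

Step 4 (asymmetric hydrogenation). Enantioface selection may be insufficient or inverted for a 2-methyl-substituted allylic alcohol, and alkene migration to the aldehyde may compete; the configuration of 7 is to be checked (Mosher ester) before going on. The fallback sets out from 6 and returns at 7 and relies on carboxylate-directed hydrogenation of the tiglic-acid-type substrate. Allylic oxidation with MnO2 (CH2Cl2, rt) gives the enal F4. Pinnick oxidation (NaClO2, NaH2PO4, 2-methyl-2-butene, t-BuOH/H2O) gives the 2-methyl-2-enoic acid F5. Hydrogenation with Ru(OAc)2(BINAP), using the ligand antipode that the tiglic acid precedent assigns to the (S)-acid (H2 4 atm, MeOH), should give the (2S)-acid F6. Reduction with LiAlH4 (THF, 0 °C) returns 7.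

Step 11 (copper-mediated enol ester formation). Protodeboronation or oxidative homocoupling of the alkenylborate may outrun C–O bond formation, and DMAP may add to the β-iodoacrylate and scramble or displace the iodide. The fallback sets out from alkyne 9 and acid 16 (bypassing step 7) and returns at 18. Ruthenium-catalysed anti-Markovnikov addition of 16 to 9 (Ru(2-methylallyl)2(dppb) 2 mol%, toluene, 65 °C) should give the (Z)-enol ester F7. Under the Heck conditions of step 12, syn insertion and syn elimination should now give the (E)-ylidenebutenolide F8. Catalytic I2 (CH2Cl2, daylight, rt) isomerises F8 to the more stable (Z)-isomer 18.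

Further compounds
F1 | step 12 | 3-{[tert-butyl(dimethyl)silyl]oxymethyl}-5-[(2S,6E,10E)-13-(furan-3-yl)-2,6,10-trimethyltrideca-6,10-dien-1-yl]furan-2(5H)-one (C5 epimers) | C/C(=C\CCc1ccoc1)CC/C=C(\C)CCC[C@H](C)CC1C=C(CO[Si](C)(C)C(C)(C)C)C(=O)O1
F2 | step 12 | tert-butyl{[3-({[tert-butyl(dimethyl)silyl]oxy}methyl)-5-[(2S,6E,10E)-13-(furan-3-yl)-2,6,10-trimethyltrideca-6,10-dien-1-yl]furan-2-yl]oxy}dimethylsilane | C/C(=C\CCc1ccoc1)CC/C=C(\C)CCC[C@H](C)Cc1cc(CO[Si](C)(C)C(C)(C)C)c(O[Si](C)(C)C(C)(C)C)o1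
F3 | step 12 | 3-{[tert-butyl(dimethyl)silyl]oxymethyl}-5-[(2S,6E,10E)-13-(furan-3-yl)-2,6,10-trimethyltrideca-6,10-dien-1-yl]-5-(phenylselanyl)furan-2(5H)-one (C5 epimers) | C/C(=C\CCc1ccoc1)CC/C=C(\C)CCC[C@H](C)CC1([Se]c2ccccc2)C=C(CO[Si](C)(C)C(C)(C)C)C(=O)O1
F4 | step 4 | (2E,6E,10E)-13-(furan-3-yl)-2,6,10-trimethyltrideca-2,6,10-trienal | C/C(=C\CCc1ccoc1)CC/C=C(\C)CC/C=C(\C)C=O
F5 | step 4 | (2E,6E,10E)-13-(furan-3-yl)-2,6,10-trimethyltrideca-2,6,10-trienoic acid | C/C(=C\CCc1ccoc1)CC/C=C(\C)CC/C=C(\C)C(=O)O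
F6 | step 4 | (2S,6E,10E)-13-(furan-3-yl)-2,6,10-trimethyltrideca-6,10-dienoic acid | C/C(=C\CCc1ccoc1)CC/C=C(\C)CCC[C@H](C)C(=O)O
F7 | step 11 | (1Z,3S,7E,11E)-14-(furan-3-yl)-3,7,11-trimethyltetradeca-1,7,11-trien-1-yl (2Z)-2-{[tert-butyl(dimethyl)silyl]oxymethyl}-3-iodoprop-2-enoate | C/C(=C\CCc1ccoc1)CC/C=C(\C)CCC[C@H](C)/C=C\OC(=O)/C(CO[Si](C)(C)C(C)(C)C)=C\I
F8 | step 11 | (5E)-3-{[tert-butyl(dimethyl)silyl]oxymethyl}-5-[(2S,6E,10E)-13-(furan-3-yl)-2,6,10-trimethyltrideca-6,10-dien-1-ylidene]furan-2(5H)-one | C/C(=C\CCc1ccoc1)CC/C=C(\C)CCC[C@H](C)/C=C1\C=C(CO[Si](C)(C)C(C)(C)C)C(=O)O1
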